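**Retrosynthetic overview**
1. The only ring (28-membered) is closed last at C15–C16 by a nickel-electrocatalytic reductive coupling of an (E)- and a (Z)-alkenyl iodide; this step also creates the (14E,16Z)-diene.
2. The open-chain precursor comes from amide coupling (C24–N) of a west–HA acid with an east α-amino ketone, then a 1,3-anti reduction at C23 directed by the C21 hydroxyl.
3. West acid C1–C15: cross-metathesis/hydrogenation joins C1–C7 to C8–C14. C2 and C13 come from invertive Grignard–triflate couplings (L-lactate, (S)-2-hydroxybutanoate), C4 from (S)-3-bromo-2-methylpropanol, C9 from (S)-epichlorohydrin; Takai olefination gives the (E)-iodide.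
4. East amine C16–C24: 2-deoxy-D-ribose supplies C19–C23 with C20 and C21. A van Leusen oxazole masks the C23 ketone and C24 amine; radical propargylation and Rh silylformylation build the (Z)-iodoalkene.
5. HA is (S)-2-hydroxypentanoic acid, esterified with the west acid before the amide coupling.

Assumption: C1–C24 number the polyketide chain of the target from the lactone carbonyl (C1) to the CH2N carbon (C24), HA is the (S)-2-hydroxypentanoyl unit, and compounds 1, 4, 8, 16, 25 and 29 are bought.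

**West fragment**

Step 1
Reactants: 1 (S)-3-bromo-2-methylpropan-1-ol
Product: 2 (R)-2-methylhex-5-en-1-ol
Conditions: allylMgBr (3 equiv), Li2CuCl4 (3 mol%), THF, −78 → 0 °C
Reagents that add atoms: allylmagnesium bromide, C=CC[Mg]Br
Why: Cu-catalysed sp3–sp3 Grignard cross-coupling (Kochi type) on the magnesium alkoxide of 1 displaces the primary bromide and leaves the bought stereocentre (future C4) untouched.

Step 2
Reactants: 2 (R)-2-methylhex-5-en-1-ol
Product: 3 (R)-6-bromo-5-methylhex-1-ene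
Conditions: CBr4, PPh3, CH2Cl2, 0 °C
Reagents that add atoms: carbon tetrabromide, BrC(Br)(Br)Br
Why: Appel bromination of a primary alcohol; the adjacent stereocentre is not involved.

Step 3
Reactants: 4 tert-butyl (S)-2-hydroxypropanoate
Product: 5 tert-butyl (S)-2-{[(trifluoromethyl)sulfonyl]oxy}propanoate
Conditions: Tf2O, 2,6-lutidine, CH2Cl2, −78 → 0 °C
Reagents that add atoms: trifluoromethanesulfonic anhydride, O=S(=O)(OS(=O)(=O)C(F)(F)F)C(F)(F)F
Why: O-triflation of an α-hydroxy ester with a hindered base at low temperature proceeds with retention and without racemisation.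

Step 4
Reactants: 3 (R)-6-bromo-5-methylhex-1-ene; 5 tert-butyl (S)-2-{[(trifluoromethyl)sulfonyl]oxy}propanoate
Product: 7 tert-butyl (2S,4R)-2,4-dimethyloct-7-enoate, via Grignard reagent 6 (not isolated)
Conditions: Mg, THF, rt; then ZnCl2 (10 mol%), 5, THF, 0 °C
Reagents that add atoms: magnesium, [Mg] (enters intermediate 6 only)
Why: ZnCl2-catalysed Grignard/α-triflyloxy-ester coupling is a clean SN2 displacement through a triorganozincate, so C2 is set by inversion of the L-lactate centre while C4 comes from 1.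

Step 5
Reactants: 8 (S)-2-(chloromethyl)oxirane
Product: 10 (S)-2-(prop-2-en-1-yl)oxirane, via chlorohydrin 9 (not isolated)
Conditions: vinylMgBr, CuI (10 mol%), THF, −40 °C; then aq. NaOH, rt
Reagents that add atoms: vinylmagnesium bromide, C=C[Mg]Br
Why: CuI-catalysed Grignard opening at the epoxide CH2 followed by Williamson closure of the chlorohydrin transposes the epoxide without touching the C–O stereocentre (future C9).

Step 6
Reactants: 10 (S)-2-(prop-2-en-1-yl)oxirane
Product: 11 (S)-hexa-1,5-dien-3-ol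
Conditions: Me3S+ I− (3.5 equiv), n-BuLi (3.3 equiv), THF, −10 °C → rt
Reagents that add atoms: trimethylsulfonium iodide, C[S+](C)C.[I-]
Why: Epoxide-to-allylic-alcohol homologation (ylide opening at CH2, then β-elimination of dimethyl sulfide) leaves the carbinol centre untouched and makes the two arms of C9 different (vinyl versus allyl).

Step 7
Reactants: 11 (S)-hexa-1,5-dien-3-ol
Product: 12 tert-butyl[(3S)-hexa-1,5-dien-3-yloxy]dimethylsilane
Conditions: TBSCl, imidazole, DMF, rt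
Reagents that add atoms: tert-butyldimethylsilyl chloride, CC(C)(C)[Si](C)(C)Cl
Why: Standard silylation of a secondary alcohol.

Step 8
Reactants: 12 tert-butyl[(3S)-hexa-1,5-dien-3-yloxy]dimethylsilane
Product: 14 (4S)-4-[(tert-butyldimethylsilyl)oxy]hex-5-en-1-ol, via alkylborane 13 (not isolated)
Conditions: 9-BBN (1.05 equiv), THF, 0 °C → rt; then NaOH, H2O2, 0 °C
Reagents that add atoms: 9-borabicyclo[3.3.1]nonane, B1C2CCCC1CCC2 (enters intermediate 13 only); hydrogen peroxide, OO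
Why: Anti-Markovnikov hydroboration–oxidation; 9-BBN attacks the unhindered homoallylic alkene much faster than the vinyl group next to the bulky silyloxy centre.

Step 9
Reactants: 14 (4S)-4-[(tert-butyldimethylsilyl)oxy]hex-5-en-1-ol
Product: 15 {[(3S)-6-bromohex-1-en-3-yl]oxy}(tert-butyl)dimethylsilane
Conditions: CBr4, PPh3, CH2Cl2, 0 °C
Reagents that add atoms: carbon tetrabromide, BrC(Br)(Br)Br
Why: Appel bromination of the primary alcohol.

Step 10
Reactants: 16 methyl (S)-2-hydroxybutanoate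
Product: 17 methyl (S)-2-{[(trifluoromethyl)sulfonyl]oxy}butanoate
Conditions: Tf2O, 2,6-lutidine, CH2Cl2, −78 → 0 °C
Reagents that add atoms: trifluoromethanesulfonic anhydride, O=S(=O)(OS(=O)(=O)C(F)(F)F)C(F)(F)F
Why: O-triflation with retention, as in step 3.

Step 11
Reactants: 15 {[(3S)-6-bromohex-1-en-3-yl]oxy}(tert-butyl)dimethylsilane; 17 methyl (S)-2-{[(trifluoromethyl)sulfonyl]oxy}butanoate
Product: 19 methyl (2S,6S)-6-[(tert-butyldimethylsilyl)oxy]-2-ethyloct-7-enoate, via Grignard reagent 18 (not isolated)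
Conditions: Mg, THF, rt; then ZnCl2 (10 mol%), 17, THF, 0 °C
Reagents that add atoms: magnesium, [Mg] (enters intermediate 18 only)
Why: The same ZnCl2-catalysed SN2 Grignard–triflate coupling sets the ethyl-bearing centre (C13) by inversion of the bought (S)-2-hydroxybutanoate centre.

Step 12
Reactants: 7 tert-butyl (2S,4R)-2,4-dimethyloct-7-enoate; 19 methyl (2S,6S)-6-[(tert-butyldimethylsilyl)oxy]-2-ethyloct-7-enoate
Product: 20 1-tert-butyl 14-methyl (2S,4R,7E,9S,13S)-9-[(tert-butyldimethylsilyl)oxy]-13-ethyl-2,4-dimethyltetradec-7-enedioate (E/Z mixture, E major)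
Conditions: 7 (2 equiv), second-generation Grubbs catalyst RuCl2(PCy3)(H2IMes)(=CHPh) (5 mol%), CH2Cl2, 40 °C
Reagents that add atoms: none
Why: Olefin cross-metathesis between a reactive terminal alkene (in excess) and the hindered allylic silyl ether, which homodimerises slowly; the C7=C8 geometry is irrelevant because it is hydrogenated next.

Step 13
Reactants: 20 diester alkene
Product: 21 1-tert-butyl 14-methyl (2S,4R,9R,13S)-9-[(tert-butyldimethylsilyl)oxy]-13-ethyl-2,4-dimethyltetradecanedioate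
Conditions: H2 (1 atm), Pd/C, EtOAc, rt
Reagents that add atoms: none
Why: Heterogeneous hydrogenation of the disubstituted alkene; esters, silyl ether and stereocentres are unaffected.

Step 14
Reactants: 21 saturated diester
Product: 22 tert-butyl (2S,4R,9R,13S)-9-[(tert-butyldimethylsilyl)oxy]-13-ethyl-2,4-dimethyl-14-oxotetradecanoate
Conditions: DIBAL-H (1.1 equiv), CH2Cl2, −78 °C
Reagents that add atoms: none
Why: Partial reduction of the methyl ester through a stable tetrahedral aluminate at −78 °C; the tert-butyl ester is inert and C13 is not epimerised at this temperature.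

Step 15
Reactants: 22 aldehyde
Product: 23 tert-butyl (2S,4R,9R,13S,14E)-9-[(tert-butyldimethylsilyl)oxy]-13-ethyl-15-iodo-2,4-dimethylpentadec-14-enoate
Conditions: CHI3, CrCl2, THF/1,4-dioxane (1:6), 0 °C → rt
Reagents that add atoms: iodoform, IC(I)I
Why: Takai olefination gives the (E)-alkenyl iodide under non-basic conditions, so the α-stereocentre C13 is preserved.

Step 16
Reactants: 23 alkenyl iodide tert-butyl ester
Product: 24 (2S,4R,9R,13S,14E)-9-[(tert-butyldimethylsilyl)oxy]-13-ethyl-15-iodo-2,4-dimethylpentadec-14-enoic acid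
Conditions: 85% aq. H3PO4, toluene, rt
Reagents that add atoms: none
Why: Mild acidolysis of the tert-butyl ester (loss of isobutene) that spares the secondary silyl ether and the alkenyl iodide.

**HA unit and west–HA acid**

Step 17
Reactants: 25 (S)-2-hydroxypentanoic acid
Product: 26 tert-butyl (S)-2-hydroxypentanoate
Conditions: t-BuOC(=NH)CCl3 (2 equiv), CH2Cl2/cyclohexane, rt
Reagents that add atoms: tert-butyl 2,2,2-trichloroacetimidate, CC(C)(C)OC(=N)C(Cl)(Cl)Cl
Why: Trichloroacetimidate tert-butylation is activated by the carboxylic acid itself, so only the acid is esterified and the stereocentre is untouched.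

Step 18
Reactants: 24 west acid; 26 tert-butyl (S)-2-hydroxypentanoate
Product: 27 (2S)-1-tert-butoxy-1-oxopentan-2-yl (2S,4R,9R,13S,14E)-9-[(tert-butyldimethylsilyl)oxy]-13-ethyl-15-iodo-2,4-dimethylpentadec-14-enoate
Conditions: EDC·HCl, DMAP (0.2 equiv), CH2Cl2, 0 °C → rt
Reagents that add atoms: none
Why: Steglich esterification; 26 has a single hydroxyl, C9–OH is protected, and low temperature with little DMAP limits epimerisation at C2.

Step 19
Reactants: 27 protected depsi-ester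
Product: 28 (2S)-2-{[(2S,4R,9R,13S,14E)-13-ethyl-9-hydroxy-15-iodo-2,4-dimethylpentadec-14-enoyl]oxy}pentanoic acid
Conditions: TFA/CH2Cl2/H2O (10:10:1), 0 °C → rt
Reagents that add atoms: none
Why: Acidolysis removes the tert-butyl ester and the silyl ether in one operation; the internal ester and alkenyl iodide are stable to acid.

**East fragment**

Step 20
Reactants: 29 2-deoxy-D-ribose
Product: 30 2-deoxy-3,4-O-isopropylidene-D-erythro-pentopyranose
Conditions: 2-methoxypropene, PPTS (cat.), EtOAc, rt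
Reagents that add atoms: 2-methoxypropene, COC(C)=C
Why: Transacetalisation onto the cis-3,4-diol of the pyranose protects C20–O and C21–O and leaves the lactol free.

Step 21
Reactants: 30 acetonide lactol
Product: 31 [(4R,5S)-2,2-dimethyl-5-(1,3-oxazol-5-ylmethyl)-1,3-dioxolan-4-yl]methanol
Conditions: TosMIC, K2CO3, MeOH, 65 °C
Reagents that add atoms: p-toluenesulfonylmethyl isocyanide, [C-]#[N+]CS(=O)(=O)c1ccc(C)cc1
Why: Van Leusen oxazole synthesis on the open-chain aldehyde tautomer; the oxazole is a masked C23 ketone and C24 amine, the C19 hydroxyl is set free, and the sugar stereocentres are untouched.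

Step 22
Reactants: 31 oxazole alcohol
Product: 32 5-{[(4S,5S)-5-(iodomethyl)-2,2-dimethyl-1,3-dioxolan-4-yl]methyl}-1,3-oxazole
Conditions: I2, PPh3, imidazole, toluene/MeCN, rt
Reagents that add atoms: iodine, II
Why: Garegg–Samuelsson iodination of the primary alcohol.

Step 23
Reactants: 32 iodide
Product: 33 5-{[(4S,5R)-5-(but-3-yn-1-yl)-2,2-dimethyl-1,3-dioxolan-4-yl]methyl}-1,3-oxazole
Conditions: Bu3SnCH=C=CH2 (2 equiv), AIBN (0.2 equiv), PhH, 80 °C
Reagents that add atoms: tributyl(propa-1,2-dien-1-yl)stannane, C=C=C[Sn](CCCC)(CCCC)CCCC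
Why: Radical-chain SH2′ propargylation: the primary C19 radical adds to the allenylstannane terminus and expels Bu3Sn•, forming C18–C19 under neutral conditions that the oxazole and acetonide tolerate.

Step 24
Reactants: 33 terminal alkyne
Product: 34 (2Z)-2-{2-[(4R,5S)-2,2-dimethyl-5-(1,3-oxazol-5-ylmethyl)-1,3-dioxolan-4-yl]ethyl}-3-[dimethyl(phenyl)silyl]prop-2-enal
Conditions: PhMe2SiH (1.1 equiv), CO (10 atm), Rh(acac)(CO)2 (1 mol%), toluene, 25 °C
Reagents that add atoms: dimethyl(phenyl)silane, C[SiH](C)c1ccccc1; carbon monoxide, [C-]#[O+]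
Why: Rh-catalysed silylformylation adds silyl (terminal carbon) and formyl (internal carbon) syn across the alkyne, which fixes the C16=C17 geometry with the future CH2OMe carbon cis to C16–Si.

Step 25
Reactants: 34 silyl enal
Product: 35 (2Z)-2-{2-[(4R,5S)-2,2-dimethyl-5-(1,3-oxazol-5-ylmethyl)-1,3-dioxolan-4-yl]ethyl}-3-[dimethyl(phenyl)silyl]prop-2-en-1-ol
Conditions: NaBH4, CeCl3·7H2O, MeOH, −20 °C
Reagents that add atoms: none
Why: Luche 1,2-reduction of the enal without alkene isomerisation.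

Step 26
Reactants: 35 allylic alcohol
Product: 36 5-{[(4S,5R)-5-{(3Z)-4-[dimethyl(phenyl)silyl]-3-(methoxymethyl)but-3-en-1-yl}-2,2-dimethyl-1,3-dioxolan-4-yl]methyl}-1,3-oxazole
Conditions: MeI (excess), Ag2O, MeCN, 40 °C, dark
Reagents that add atoms: iodomethane, CI
Why: Purdie methylation under neutral conditions avoids the base-induced 1,4-silyl shift of a (Z)-γ-silyl allylic alkoxide.

Step 27
Reactants: 36 vinylsilane
Product: 37 5-{[(4S,5R)-5-[(3Z)-4-iodo-3-(methoxymethyl)but-3-en-1-yl]-2,2-dimethyl-1,3-dioxolan-4-yl]methyl}-1,3-oxazole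
Conditions: NIS, MeCN/ClCH2CN (4:1), 0 °C
Reagents that add atoms: N-iodosuccinimide, O=C1CCC(=O)N1I
Why: Ipso-iododesilylation of the vinylsilane proceeds with retention, giving the (Z)-alkenyl iodide (iodine cis to CH2OMe).

Step 28
Reactants: 37 oxazole alkenyl iodide
Product: 38 (4S,5R,8Z)-1-amino-4,5-dihydroxy-9-iodo-8-(methoxymethyl)non-8-en-2-one hydrochloride
Conditions: 2 M aq. HCl/THF (1:1), 50 °C
Reagents that add atoms: hydrogen chloride, Cl
Why: Acid hydrolysis opens the 5-alkyl oxazole to the α-amino ketone (loss of C2 as formic acid) and cleaves the acetonide, which frees the C21 hydroxyl needed to direct step 30.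

**Fragment union and endgame**

Step 29
Reactants: 28 west–HA acid; 38 east amino ketone hydrochloride
Product: 39 (2S)-1-{[(4S,5R,8Z)-4,5-dihydroxy-9-iodo-8-(methoxymethyl)-2-oxonon-8-en-1-yl]amino}-1-oxopentan-2-yl (2S,4R,9R,13S,14E)-13-ethyl-9-hydroxy-15-iodo-2,4-dimethylpentadec-14-enoate
Conditions: EDC·HCl, HOAt, N-methylmorpholine, DMF, 0 °C → rt
Reagents that add atoms: none
Why: Carbodiimide/HOAt amide coupling; the amine, freed in situ, is acylated far faster than the hydroxyl groups, and the HOAt ester limits epimerisation at the HA centre.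

Step 30
Reactants: 39 keto-diol amide
Product: 40 (2S)-1-{[(2S,4S,5R,8Z)-2,4,5-trihydroxy-9-iodo-8-(methoxymethyl)non-8-en-1-yl]amino}-1-oxopentan-2-yl (2S,4R,9R,13S,14E)-13-ethyl-9-hydroxy-15-iodo-2,4-dimethylpentadec-14-enoate
Conditions: Me4NBH(OAc)3, MeCN/AcOH (1:1), −30 °C
Reagents that add atoms: none
Why: Evans–Saksena reduction: the C21 hydroxyl binds the triacetoxyborohydride and delivers hydride intramolecularly through a chair transition state, giving the 1,3-anti diol and so the 23S centre from the bought C21 centre.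

Step 31
Reactants: 40 open-chain bis(alkenyl iodide)
Product: 41 CNP0221503.2 (target)
Conditions: NiBr2(dme) (20 mol%), 4,4′-di-tert-butyl-2,2′-bipyridine (24 mol%), n-Bu4NBr, DMA, undivided cell, Zn anode, Ni-foam cathode, constant current (about 2.2 F/mol), 40 added by syringe pump (final 1 mM), rt
Reagents that add atoms: none
Why: Proposed new method: a nickel-electrocatalytic intramolecular reductive cross-coupling of two unlike alkenyl iodides, in which cathodically formed zerovalent nickel–bipyridine inserts into the less hindered (E)-alkenyl iodide, the divalent alkenylnickel iodide is reduced to a monovalent alkenylnickel species that adds the tethered (Z)-alkenyl iodide, and the trivalent dialkenylnickel intermediate reductively eliminates the C15–C16 bond with retention at both alkenes, closing the 28-membered ring and creating the (14E,16Z)-diene under high dilution while the zinc anode takes up iodide; closest known reaction type is the nickel-catalysed electroreductive homocoupling of alkenyl halides and the nickel/palladium cross-electrophile coupling of alkenyl halides with alkenyl triflates to 1,3-dienes, neither shown for macrocyclisation.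

**Compound list**

1 | (S)-3-bromo-2-methylpropan-1-ol | OC[C@H](C)CBr | starting material
2 | (R)-2-methylhex-5-en-1-ol | OC[C@H](C)CCC=C | intermediate
3 | (R)-6-bromo-5-methylhex-1-ene | BrC[C@H](C)CCC=C | intermediate
4 | tert-butyl (S)-2-hydroxypropanoate (tert-butyl L-lactate) | C[C@H](O)C(=O)OC(C)(C)C | starting material
5 | tert-butyl (S)-2-{[(trifluoromethyl)sulfonyl]oxy}propanoate | C[C@H](OS(=O)(=O)C(F)(F)F)C(=O)OC(C)(C)C | intermediate
6 | [(2R)-2-methylhex-5-en-1-yl]magnesium bromide | Br[Mg]C[C@H](C)CCC=C | intermediate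
7 | tert-butyl (2S,4R)-2,4-dimethyloct-7-enoate | CC(C)(C)OC(=O)[C@@H](C)C[C@H](C)CCC=C | intermediate
8 | (S)-2-(chloromethyl)oxirane ((S)-epichlorohydrin) | ClC[C@@H]1CO1 | starting material
9 | (S)-1-chloropent-4-en-2-ol | ClC[C@@H](O)CC=C | intermediate
10 | (S)-2-(prop-2-en-1-yl)oxirane | C=CC[C@H]1CO1 | intermediate
11 | (S)-hexa-1,5-dien-3-ol | C=C[C@@H](O)CC=C | intermediate
12 | tert-butyl[(3S)-hexa-1,5-dien-3-yloxy]dimethylsilane | C=C[C@@H](O[Si](C)(C)C(C)(C)C)CC=C | intermediate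
13 | 9-{(4S)-4-[(tert-butyldimethylsilyl)oxy]hex-5-en-1-yl}-9-borabicyclo[3.3.1]nonane | C=C[C@@H](O[Si](C)(C)C(C)(C)C)CCCB1C2CCCC1CCC2 | intermediate
14 | (4S)-4-[(tert-butyldimethylsilyl)oxy]hex-5-en-1-ol | C=C[C@@H](O[Si](C)(C)C(C)(C)C)CCCO | intermediate
15 | {[(3S)-6-bromohex-1-en-3-yl]oxy}(tert-butyl)dimethylsilane | C=C[C@@H](O[Si](C)(C)C(C)(C)C)CCCBr | intermediate
16 | methyl (S)-2-hydroxybutanoate | CC[C@H](O)C(=O)OC | starting material
17 | methyl (S)-2-{[(trifluoromethyl)sulfonyl]oxy}butanoate | CC[C@H](OS(=O)(=O)C(F)(F)F)C(=O)OC | intermediate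
18 | {(4S)-4-[(tert-butyldimethylsilyl)oxy]hex-5-en-1-yl}magnesium bromide | C=C[C@@H](O[Si](C)(C)C(C)(C)C)CCC[Mg]Br | intermediate
19 | methyl (2S,6S)-6-[(tert-butyldimethylsilyl)oxy]-2-ethyloct-7-enoate | C=C[C@@H](O[Si](C)(C)C(C)(C)C)CCC[C@H](CC)C(=O)OC | intermediate
20 | 1-tert-butyl 14-methyl (2S,4R,7E,9S,13S)-9-[(tert-butyldimethylsilyl)oxy]-13-ethyl-2,4-dimethyltetradec-7-enedioate (E major) | CC(C)(C)OC(=O)[C@@H](C)C[C@H](C)CC/C=C/[C@@H](O[Si](C)(C)C(C)(C)C)CCC[C@H](CC)C(=O)OC | intermediate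
21 | 1-tert-butyl 14-methyl (2S,4R,9R,13S)-9-[(tert-butyldimethylsilyl)oxy]-13-ethyl-2,4-dimethyltetradecanedioate | CC(C)(C)OC(=O)[C@@H](C)C[C@H](C)CCCC[C@@H](O[Si](C)(C)C(C)(C)C)CCC[C@H](CC)C(=O)OC | intermediate
22 | tert-butyl (2S,4R,9R,13S)-9-[(tert-butyldimethylsilyl)oxy]-13-ethyl-2,4-dimethyl-14-oxotetradecanoate | CC(C)(C)OC(=O)[C@@H](C)C[C@H](C)CCCC[C@@H](O[Si](C)(C)C(C)(C)C)CCC[C@H](CC)C=O | intermediate
23 | tert-butyl (2S,4R,9R,13S,14E)-9-[(tert-butyldimethylsilyl)oxy]-13-ethyl-15-iodo-2,4-dimethylpentadec-14-enoate | CC(C)(C)OC(=O)[C@@H](C)C[C@H](C)CCCC[C@@H](O[Si](C)(C)C(C)(C)C)CCC[C@H](CC)/C=C/I | intermediate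
24 | (2S,4R,9R,13S,14E)-9-[(tert-butyldimethylsilyl)oxy]-13-ethyl-15-iodo-2,4-dimethylpentadec-14-enoic acid | OC(=O)[C@@H](C)C[C@H](C)CCCC[C@@H](O[Si](C)(C)C(C)(C)C)CCC[C@H](CC)/C=C/I | intermediate
25 | (S)-2-hydroxypentanoic acid | CCC[C@H](O)C(=O)O | starting material
26 | tert-butyl (S)-2-hydroxypentanoate | CCC[C@H](O)C(=O)OC(C)(C)C | intermediate
27 | (2S)-1-tert-butoxy-1-oxopentan-2-yl (2S,4R,9R,13S,14E)-9-[(tert-butyldimethylsilyl)oxy]-13-ethyl-15-iodo-2,4-dimethylpentadec-14-enoate | CCC[C@H](OC(=O)[C@@H](C)C[C@H](C)CCCC[C@@H](O[Si](C)(C)C(C)(C)C)CCC[C@H](CC)/C=C/I)C(=O)OC(C)(C)C | intermediate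
28 | (2S)-2-{[(2S,4R,9R,13S,14E)-13-ethyl-9-hydroxy-15-iodo-2,4-dimethylpentadec-14-enoyl]oxy}pentanoic acid | CCC[C@H](OC(=O)[C@@H](C)C[C@H](C)CCCC[C@@H](O)CCC[C@H](CC)/C=C/I)C(=O)O | intermediate
29 | 2-deoxy-D-ribose ((3S,4R)-3,4,5-trihydroxypentanal, drawn open-chain) | OC[C@@H](O)[C@@H](O)CC=O | starting material
30 | 2-deoxy-3,4-O-isopropylidene-D-erythro-pentopyranose (anomer mixture) | O1C[C@@H](OC2(C)C)[C@@H](O2)CC1O | intermediate
31 | [(4R,5S)-2,2-dimethyl-5-(1,3-oxazol-5-ylmethyl)-1,3-dioxolan-4-yl]methanol | OC[C@@H](OC1(C)C)[C@@H](O1)Cc2cnco2 | intermediate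
32 | 5-{[(4S,5S)-5-(iodomethyl)-2,2-dimethyl-1,3-dioxolan-4-yl]methyl}-1,3-oxazole | IC[C@@H](OC1(C)C)[C@@H](O1)Cc2cnco2 | intermediate
33 | 5-{[(4S,5R)-5-(but-3-yn-1-yl)-2,2-dimethyl-1,3-dioxolan-4-yl]methyl}-1,3-oxazole | C#CCC[C@@H](OC1(C)C)[C@@H](O1)Cc2cnco2 | intermediate
34 | (2Z)-2-{2-[(4R,5S)-2,2-dimethyl-5-(1,3-oxazol-5-ylmethyl)-1,3-dioxolan-4-yl]ethyl}-3-[dimethyl(phenyl)silyl]prop-2-enal | O=C/C(CC[C@@H](OC1(C)C)[C@@H](O1)Cc2cnco2)=C\[Si](C)(C)c3ccccc3 | intermediate
35 | (2Z)-2-{2-[(4R,5S)-2,2-dimethyl-5-(1,3-oxazol-5-ylmethyl)-1,3-dioxolan-4-yl]ethyl}-3-[dimethyl(phenyl)silyl]prop-2-en-1-ol | OC/C(CC[C@@H](OC1(C)C)[C@@H](O1)Cc2cnco2)=C\[Si](C)(C)c3ccccc3 | intermediate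
36 | 5-{[(4S,5R)-5-{(3Z)-4-[dimethyl(phenyl)silyl]-3-(methoxymethyl)but-3-en-1-yl}-2,2-dimethyl-1,3-dioxolan-4-yl]methyl}-1,3-oxazole | COC/C(CC[C@@H](OC1(C)C)[C@@H](O1)Cc2cnco2)=C\[Si](C)(C)c3ccccc3 | intermediate
37 | 5-{[(4S,5R)-5-[(3Z)-4-iodo-3-(methoxymethyl)but-3-en-1-yl]-2,2-dimethyl-1,3-dioxolan-4-yl]methyl}-1,3-oxazole | COC/C(CC[C@@H](OC1(C)C)[C@@H](O1)Cc2cnco2)=C\I | intermediate
38 | (4S,5R,8Z)-1-amino-4,5-dihydroxy-9-iodo-8-(methoxymethyl)non-8-en-2-one hydrochloride | COC/C(CC[C@@H](O)[C@@H](O)CC(=O)CN)=C\I.Cl | intermediate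
39 | (2S)-1-{[(4S,5R,8Z)-4,5-dihydroxy-9-iodo-8-(methoxymethyl)-2-oxonon-8-en-1-yl]amino}-1-oxopentan-2-yl (2S,4R,9R,13S,14E)-13-ethyl-9-hydroxy-15-iodo-2,4-dimethylpentadec-14-enoate | CCC[C@H](OC(=O)[C@@H](C)C[C@H](C)CCCC[C@@H](O)CCC[C@H](CC)/C=C/I)C(=O)NCC(=O)C[C@H](O)[C@H](O)CC/C(COC)=C/I | intermediate
40 | (2S)-1-{[(2S,4S,5R,8Z)-2,4,5-trihydroxy-9-iodo-8-(methoxymethyl)non-8-en-1-yl]amino}-1-oxopentan-2-yl (2S,4R,9R,13S,14E)-13-ethyl-9-hydroxy-15-iodo-2,4-dimethylpentadec-14-enoate | CCC[C@H](OC(=O)[C@@H](C)C[C@H](C)CCCC[C@@H](O)CCC[C@H](CC)/C=C/I)C(=O)NC[C@@H](O)C[C@H](O)[C@H](O)CC/C(COC)=C/I | intermediate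
41 | CNP0221503.2, the 28-membered lactone–lactam (2S,4R,9R,13S,14E,16Z,20R,21S,23S in target numbering, HA centre S) | CCC[C@@H]1OC(=O)[C@@H](C)C[C@H](C)CCCC[C@@H](O)CCC[C@H](CC)/C=C/C=C(\COC)CC[C@@H](O)[C@@H](O)C[C@H](O)CNC1=O | target

**Step count and risks**

Total: 31 steps. Longest linear sequence: 16 steps (8 → 41 through steps 5–9, 11–16, 18, 19, 29–31).

The three steps most likely to fail:

Step 31 (the proposed electrochemical macrocyclisation; risks are oligomerisation, hydrodeiodination and loss of the Z geometry at nickel). The fallback sets out from 40 and comes back to the route at 41, using a known Stille–Kelly ring closure. With Pd(PPh3)4 (10 mol%) and Me3SnSnMe3 (1.05 equiv) in toluene/DMF at 90 °C and 2 mM, the less hindered (E)-alkenyl iodide is stannylated in the flask to the (14E)-15-(trimethylstannyl) analogue of 40 F1, which closes by intramolecular Stille coupling onto the (Z)-alkenyl iodide to give 41.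

Step 24 (silylformylation; the oxazole may bind rhodium, and regio- or Z-selectivity may erode). The fallback sets out from 33 and comes back at 37 by a carbometalation/cross-coupling sequence. Pd(PPh3)4-catalysed syn silylstannation with Me3SiSnBu3 (THF, 65 °C) gives 5-{[(4S,5R)-2,2-dimethyl-5-[(3Z)-3-(tributylstannyl)-4-(trimethylsilyl)but-3-en-1-yl]-1,3-dioxolan-4-yl]methyl}-1,3-oxazole F2. Iododestannylation (I2, CH2Cl2, 0 °C) gives 5-{[(4S,5R)-5-[(3Z)-3-iodo-4-(trimethylsilyl)but-3-en-1-yl]-2,2-dimethyl-1,3-dioxolan-4-yl]methyl}-1,3-oxazole F3. Stille coupling with Bu3SnCH2OMe (Pd2(dba)3, AsPh3, CuI, NMP, 50 °C) gives 5-{[(4S,5R)-5-[(3Z)-3-(methoxymethyl)-4-(trimethylsilyl)but-3-en-1-yl]-2,2-dimethyl-1,3-dioxolan-4-yl]methyl}-1,3-oxazole F4. Iododesilylation with NIS as in step 27 then gives 37.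

Step 21 (van Leusen reaction on a lactol whose open form is a base-sensitive β-alkoxy aldehyde). The fallback sets out from 30 and comes back at 31 by acylating a metalated isocyanide instead. Oxidation of the lactol (TEMPO cat., PhI(OAc)2, CH2Cl2) gives 2-deoxy-3,4-O-isopropylidene-D-erythro-pentono-1,5-lactone F5. Lithiomethyl isocyanide (CH3NC, n-BuLi, THF, −78 °C) adds to the lactone carbonyl and the resulting α-isocyano ketone cyclises to the same oxazole 31 with the C19 hydroxyl set free.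

**Further compounds**

F1 | step 31 | (2S)-1-{[(2S,4S,5R,8Z)-2,4,5-trihydroxy-9-iodo-8-(methoxymethyl)non-8-en-1-yl]amino}-1-oxopentan-2-yl (2S,4R,9R,13S,14E)-13-ethyl-9-hydroxy-2,4-dimethyl-15-(trimethylstannyl)pentadec-14-enoate | CCC[C@H](OC(=O)[C@@H](C)C[C@H](C)CCCC[C@@H](O)CCC[C@H](CC)/C=C/[Sn](C)(C)C)C(=O)NC[C@@H](O)C[C@H](O)[C@H](O)CC/C(COC)=C/I
F2 | step 24 | 5-{[(4S,5R)-2,2-dimethyl-5-[(3Z)-3-(tributylstannyl)-4-(trimethylsilyl)but-3-en-1-yl]-1,3-dioxolan-4-yl]methyl}-1,3-oxazole | C[Si](C)(C)/C=C(\[Sn](CCCC)(CCCC)CCCC)CC[C@@H](OC1(C)C)[C@@H](O1)Cc2cnco2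
F3 | step 24 | 5-{[(4S,5R)-5-[(3Z)-3-iodo-4-(trimethylsilyl)but-3-en-1-yl]-2,2-dimethyl-1,3-dioxolan-4-yl]methyl}-1,3-oxazole | C[Si](C)(C)/C=C(\I)CC[C@@H](OC1(C)C)[C@@H](O1)Cc2cnco2
F4 | step 24 | 5-{[(4S,5R)-5-[(3Z)-3-(methoxymethyl)-4-(trimethylsilyl)but-3-en-1-yl]-2,2-dimethyl-1,3-dioxolan-4-yl]methyl}-1,3-oxazole | C[Si](C)(C)/C=C(\COC)CC[C@@H](OC1(C)C)[C@@H](O1)Cc2cnco2
F5 | step 21 | 2-deoxy-3,4-O-isopropylidene-D-erythro-pentono-1,5-lactone | O1C[C@@H](OC2(C)C)[C@@H](O2)CC1=O
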